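**Retrosynthetic overview**
1. The target comes from global hydrogenolysis of a pentabenzyl precursor, which comes from O-methylation of the one free 2'-OH, which comes from esterifying a ring A acid onto O-4' of a B–C depside (A–B link).
2. The B–C depside is cut into the ring C phenol and an open-chain triketo-acylketene released from a diketo-dioxinone; one operation forms the O-4–C7' ester bond and then the C1'–C6' bond of ring B.
3. The strategy rests on ring B having the acetate-tetraketide pattern (carboxyl carbon C7' on C1', oxygens on C2' and C4', methyl on C6') with C7' bonded to O-4 of ring C, so the ester and the benzene ring both map onto one 3,5,7-trioxooctanoyl chain.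
4. Ring order: ring C (from orsellinic acid) and ring A (from methyl orsellinate, hydroxylated at C5) are purchased arenes; ring B is the only ring constructed, and it is grown on ring C; ring A is attached afterwards.
5. The target has no stereocentre; the only control problems are chemo- and regioselectivity among the phenols.

Key step: step 7

Remark: locants 1–6 are used for ring C, 1'–6' for ring B (C7' is its carboxyl carbon) and C1 (ester carbon) to C8 (methyl) for the open tetraketide chain; orsellinic acid, methyl orsellinate and 2,2,6-trimethyl-4H-1,3-dioxin-4-one are taken as purchasable.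

**Route**

Step 1
Reactants: 1 2,2,6-trimethyl-4H-1,3-dioxin-4-one
Product: 2 keto-dioxinone 2,2-dimethyl-6-(2-oxopropyl)-4H-1,3-dioxin-4-one
Conditions: LiN(SiMe3)2 (excess), THF, −78 °C; AcCl, −78 → −20 °C; aq. NH4Cl
Reagents that add atoms: acetyl chloride, CC(=O)Cl
Why: The lithium dienolate of 1 should be C-acylated by the acid chloride at its terminal (6-methyl) carbon, a vinylogous Claisen acylation that is the standard entry to keto-dioxinones; the excess base keeps the more acidic product deprotonated.

Step 2
Reactants: 2 keto-dioxinone 2,2-dimethyl-6-(2-oxopropyl)-4H-1,3-dioxin-4-one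
Product: 3 diketo-dioxinone 6-(2,4-dioxopentyl)-2,2-dimethyl-4H-1,3-dioxin-4-one
Conditions: LiN(iPr)2 (3 equiv), THF, −78 °C; 1-acetylimidazole, −78 → −40 °C; aq. HCl to pH 3
Reagents that add atoms: 1-acetylimidazole, CC(=O)n1ccnc1
Why: This is a crossed Claisen condensation of a 1,3-dianion: after the doubly activated CH2 is deprotonated, the second deprotonation at the terminal methyl gives the more reactive carbanion, which should attack the mild acyl imidazole, and the dioxinone ring survives at low temperature.

Step 3
Reactants: 4 orsellinic acid (2,4-dihydroxy-6-methylbenzoic acid)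
Product: 5 benzyl orsellinate (benzyl 2,4-dihydroxy-6-methylbenzoate)
Conditions: BnBr, KHCO3, DMF, rt
Reagents that add atoms: benzyl bromide, BrCc1ccccc1
Why: In this SN2 O-alkylation of a carboxylate, KHCO3 ionizes only the carboxylic acid, so the benzyl group should go to the carboxylate while both phenols stay free, and room temperature avoids decarboxylation.

Step 4
Reactants: 5 benzyl orsellinate (benzyl 2,4-dihydroxy-6-methylbenzoate)
Product: 6 benzyl 2-hydroxy-6-methyl-4-[(triisopropylsilyl)oxy]benzoate
Conditions: iPr3SiCl (1.05 equiv), imidazole, CH2Cl2, 0 °C → rt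
Reagents that add atoms: chlorotriisopropylsilane, CC(C)[Si](Cl)(C(C)C)C(C)C
Why: Silyl ether formation should be selective for the 4-OH, which is free and accessible, whereas the 2-OH is hydrogen-bonded to the ester carbonyl and flanked by it.

Step 5
Reactants: 6 benzyl 2-hydroxy-6-methyl-4-[(triisopropylsilyl)oxy]benzoate
Product: 7 benzyl 2-(benzyloxy)-6-methyl-4-[(triisopropylsilyl)oxy]benzoate
Conditions: BnBr, K2CO3, Bu4NI (cat.), dry acetone, reflux
Reagents that add atoms: benzyl bromide, BrCc1ccccc1
Why: This Williamson etherification caps the remaining hydrogen-bonded phenol under anhydrous conditions; the bulky triisopropylsilyl aryl ether, chosen over a smaller silyl group for this reason, should withstand carbonate in acetone.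

Step 6
Reactants: 7 benzyl 2-(benzyloxy)-6-methyl-4-[(triisopropylsilyl)oxy]benzoate
Product: 8 ring C phenol benzyl 2-(benzyloxy)-4-hydroxy-6-methylbenzoate
Conditions: Bu4NF, AcOH, THF, 0 °C
Reagents that add atoms: none
Why: Fluoride-induced desilylation is driven by the strong Si–F bond; acetic acid buffers the liberated phenoxide, and the benzyl ether and benzyl ester are inert to fluoride.

Step 7
Reactants: 3 diketo-dioxinone 6-(2,4-dioxopentyl)-2,2-dimethyl-4H-1,3-dioxin-4-one; 8 ring C phenol benzyl 2-(benzyloxy)-4-hydroxy-6-methylbenzoate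
Product: 12 B–C depside benzyl 2-(benzyloxy)-4-[(2,4-dihydroxy-6-methylbenzoyl)oxy]-6-methylbenzoate, via acylketene 9 (not isolated), via aryl trioxooctanoate 10 (not isolated), via aldol carbinol 11 (not isolated)
Conditions: toluene, 110 °C (3 added slowly to 8); then Et3N (0.2 equiv), CH2Cl2, 0 °C → rt; then CF3CO2H (cat.)
Reagents that add atoms: none
Why: Proposed new method: thermolysis of 3 should expel acetone by retro-[4+2] fragmentation to acylketene 9, and the 4-OH of 8, the only free nucleophile present, should add to the ketene carbon to give aryl trioxooctanoate 10 (new O-4–C7' ester bond); the closest known reaction type is the dioxinone thermolysis, alcohol capture and base-induced aldol aromatization that turns diketo-dioxinones into alkyl resorcylates, together with the known acetoacetylation of phenols by simple acylketenes, so only the pairing of a phenol with the triketo-ketene is untested. Catalytic Et3N should then enolize C2 of 10, the methylene between ester and ketone, and ring B is closed by a 6-(enolexo)-exo-trig aldol addition of C2 to the C7 methyl ketone (new C1'–C6' bond) to give carbinol 11, which loses water under a trace of acid and tautomerizes to the arene. The two stereocentres of 11 disappear on aromatization, so no stereocontrol is required. Two selectivities are needed: phenol capture must outrun internal capture of 9 by its own C5 enol (2-pyranone formation), which slow addition of 3 to a hot concentrated solution of 8 should secure, and the C2-to-C7 aldol must beat C8-to-C3 aldol, Claisen closure and lactonization with loss of the aryloxide, which the higher acidity of C2 and a weak amine base in an aprotic solvent at 0 °C should favour. Because the ester is formed before ring B exists, no 2,6-disubstituted benzoic acid has to be esterified, and 12 should emerge with a hydrogen-bonded 2'-OH and a free 4'-OH, the differentiation the next two steps rely on.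

Step 8
Reactants: 13 methyl orsellinate (methyl 2,4-dihydroxy-6-methylbenzoate)
Product: 15 methyl 2,4,5-trihydroxy-6-methylbenzoate, via aryl sulfate 14 (not isolated)
Conditions: K2S2O8, aq. NaOH, 5 → 20 °C, N2; then aq. HCl, 80 °C
Reagents that add atoms: potassium peroxodisulfate, [K+].[K+].[O-]S(=O)(=O)OOS(=O)(=O)[O-]
Why: In this Elbs persulfate oxidation the phenolate attacks a peroxide oxygen through the carbon para to O-2, and C5 is the open position of that kind (also ortho to O-4, while C1 para to O-4 is blocked); the aryl sulfate resists further oxidation and is then cleaved by hot acid that the hindered methyl ester tolerates.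

Step 9
Reactants: 15 methyl 2,4,5-trihydroxy-6-methylbenzoate
Product: 16 methyl 2,4,5-tris(benzyloxy)-6-methylbenzoate
Conditions: BnBr, K2CO3, degassed DMF, 60 °C, Ar
Reagents that add atoms: benzyl bromide, BrCc1ccccc1
Why: Threefold Williamson O-benzylation in warm DMF should also alkylate the chelated 2-OH, and exclusion of air prevents oxidation of the electron-rich triol to a quinone before it is capped.

Step 10
Reactants: 16 methyl 2,4,5-tris(benzyloxy)-6-methylbenzoate
Product: 17 ring A acid 2,4,5-tris(benzyloxy)-6-methylbenzoic acid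
Conditions: KOH, DMSO–H2O, 90 °C; then aq. HCl
Reagents that add atoms: potassium hydroxide, [K+].[OH-]
Why: Saponification of a 2,6-disubstituted benzoate needs poorly solvated hydroxide in hot aqueous DMSO; the benzyl ethers are stable to base and the acid is liberated on acidification.

Step 11
Reactants: 12 B–C depside benzyl 2-(benzyloxy)-4-[(2,4-dihydroxy-6-methylbenzoyl)oxy]-6-methylbenzoate; 17 ring A acid 2,4,5-tris(benzyloxy)-6-methylbenzoic acid
Product: 19 benzyl 2-(benzyloxy)-4-[(2-hydroxy-6-methyl-4-{[2,4,5-tris(benzyloxy)-6-methylbenzoyl]oxy}benzoyl)oxy]-6-methylbenzoate, via mixed anhydride 18 (not isolated)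
Conditions: (CF3CO)2O, toluene, rt
Reagents that add atoms: none
Why: In this depside esterification through a mixed trifluoroacetic anhydride, the electron-rich, doubly ortho-substituted aroyl group ionizes towards an acylium ion that is insensitive to the steric hindrance, and it should be taken up by the free 4'-OH while the 2'-OH, hydrogen-bonded to the neighbouring ester carbonyl, stays unreacted.

Step 12
Reactants: 19 benzyl 2-(benzyloxy)-4-[(2-hydroxy-6-methyl-4-{[2,4,5-tris(benzyloxy)-6-methylbenzoyl]oxy}benzoyl)oxy]-6-methylbenzoate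
Product: 20 benzyl 2-(benzyloxy)-4-[(2-methoxy-6-methyl-4-{[2,4,5-tris(benzyloxy)-6-methylbenzoyl]oxy}benzoyl)oxy]-6-methylbenzoate
Conditions: MeI, K2CO3, acetone, rt → 40 °C
Reagents that add atoms: iodomethane, CI
Why: Williamson O-methylation should act on the single free phenol, and the two aryl esters, both derived from 2,6-disubstituted benzoic acids, are shielded from attack by the phenoxide under these mild conditions.

Step 13
Reactants: 20 benzyl 2-(benzyloxy)-4-[(2-methoxy-6-methyl-4-{[2,4,5-tris(benzyloxy)-6-methylbenzoyl]oxy}benzoyl)oxy]-6-methylbenzoate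
Product: 21 2-hydroxy-4-[(2-methoxy-6-methyl-4-{[2,4,5-trihydroxy-6-methylbenzoyl]oxy}benzoyl)oxy]-6-methylbenzoic acid
Conditions: H2 (1 atm), 10% Pd/C, EtOAc–THF, rt
Reagents that add atoms: none
Why: Catalytic hydrogenolysis should remove the four benzyl ethers and the benzyl ester under neutral conditions, leaving the aryl esters and the aryl methyl ether untouched and avoiding depside cleavage or decarboxylation.

**Compound list**
1 | 2,2,6-trimethyl-4H-1,3-dioxin-4-one | CC1=CC(=O)OC(C)(C)O1 | starting material
2 | 2,2-dimethyl-6-(2-oxopropyl)-4H-1,3-dioxin-4-one (keto-dioxinone) | CC(=O)CC1=CC(=O)OC(C)(C)O1 | intermediate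
3 | 6-(2,4-dioxopentyl)-2,2-dimethyl-4H-1,3-dioxin-4-one (diketo-dioxinone) | CC(=O)CC(=O)CC1=CC(=O)OC(C)(C)O1 | intermediate
4 | orsellinic acid (2,4-dihydroxy-6-methylbenzoic acid) | Cc1cc(O)cc(O)c1C(=O)O | starting material
5 | benzyl 2,4-dihydroxy-6-methylbenzoate | Cc1cc(O)cc(O)c1C(=O)OCc1ccccc1 | intermediate
6 | benzyl 2-hydroxy-6-methyl-4-[(triisopropylsilyl)oxy]benzoate | Cc1cc(O[Si](C(C)C)(C(C)C)C(C)C)cc(O)c1C(=O)OCc1ccccc1 | intermediate
7 | benzyl 2-(benzyloxy)-6-methyl-4-[(triisopropylsilyl)oxy]benzoate | Cc1cc(O[Si](C(C)C)(C(C)C)C(C)C)cc(OCc2ccccc2)c1C(=O)OCc1ccccc1 | intermediate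
8 | benzyl 2-(benzyloxy)-4-hydroxy-6-methylbenzoate (ring C phenol) | Cc1cc(O)cc(OCc2ccccc2)c1C(=O)OCc1ccccc1 | intermediate
9 | oct-1-ene-1,3,5,7-tetrone (acylketene) | CC(=O)CC(=O)CC(=O)C=C=O | intermediate
10 | 3-(benzyloxy)-4-[(benzyloxy)carbonyl]-5-methylphenyl 3,5,7-trioxooctanoate | CC(=O)CC(=O)CC(=O)CC(=O)Oc1cc(C)c(C(=O)OCc2ccccc2)c(OCc2ccccc2)c1 | intermediate
11 | 3-(benzyloxy)-4-[(benzyloxy)carbonyl]-5-methylphenyl 2-hydroxy-2-methyl-4,6-dioxocyclohexane-1-carboxylate (mixture of stereoisomers, both centres lost on aromatization) | CC1(O)CC(=O)CC(=O)C1C(=O)Oc1cc(C)c(C(=O)OCc2ccccc2)c(OCc2ccccc2)c1 | intermediate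
12 | benzyl 2-(benzyloxy)-4-[(2,4-dihydroxy-6-methylbenzoyl)oxy]-6-methylbenzoate (B–C depside) | Cc1cc(O)cc(O)c1C(=O)Oc1cc(C)c(C(=O)OCc2ccccc2)c(OCc2ccccc2)c1 | intermediate
13 | methyl orsellinate (methyl 2,4-dihydroxy-6-methylbenzoate) | COC(=O)c1c(C)cc(O)cc1O | starting material
14 | methyl 2,4-dihydroxy-6-methyl-5-(sulfooxy)benzoate (present as its salt) | COC(=O)c1c(C)c(OS(=O)(=O)O)c(O)cc1O | intermediate
15 | methyl 2,4,5-trihydroxy-6-methylbenzoate | COC(=O)c1c(C)c(O)c(O)cc1O | intermediate
16 | methyl 2,4,5-tris(benzyloxy)-6-methylbenzoate | COC(=O)c1c(C)c(OCc2ccccc2)c(OCc2ccccc2)cc1OCc1ccccc1 | intermediate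
17 | 2,4,5-tris(benzyloxy)-6-methylbenzoic acid (ring A acid) | Cc1c(OCc2ccccc2)c(OCc2ccccc2)cc(OCc2ccccc2)c1C(=O)O | intermediate
18 | 2,4,5-tris(benzyloxy)-6-methylbenzoic trifluoroacetic anhydride | Cc1c(OCc2ccccc2)c(OCc2ccccc2)cc(OCc2ccccc2)c1C(=O)OC(=O)C(F)(F)F | intermediate
19 | benzyl 2-(benzyloxy)-4-[(2-hydroxy-6-methyl-4-{[2,4,5-tris(benzyloxy)-6-methylbenzoyl]oxy}benzoyl)oxy]-6-methylbenzoate | Cc1c(OCc2ccccc2)c(OCc2ccccc2)cc(OCc2ccccc2)c1C(=O)Oc1cc(C)c(C(=O)Oc2cc(C)c(C(=O)OCc3ccccc3)c(OCc3ccccc3)c2)c(O)c1 | intermediate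
20 | benzyl 2-(benzyloxy)-4-[(2-methoxy-6-methyl-4-{[2,4,5-tris(benzyloxy)-6-methylbenzoyl]oxy}benzoyl)oxy]-6-methylbenzoate | COc1cc(OC(=O)c2c(OCc3ccccc3)cc(OCc3ccccc3)c(OCc3ccccc3)c2C)cc(C)c1C(=O)Oc1cc(C)c(C(=O)OCc2ccccc2)c(OCc2ccccc2)c1 | intermediate
21 | 2-hydroxy-4-[(2-methoxy-6-methyl-4-{[2,4,5-trihydroxy-6-methylbenzoyl]oxy}benzoyl)oxy]-6-methylbenzoic acid | COc1cc(OC(=O)c2c(O)cc(O)c(O)c2C)cc(C)c1C(=O)Oc1cc(C)c(C(=O)O)c(O)c1 | target

**Step count and risks**

Total step count: 13 steps. Longest linear sequence: 8 steps (steps 3, 4, 5, 6, 7, 11, 12, 13, from orsellinic acid 4).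

Steps most likely to fail:

1. Step 7. The acylketene may be captured by its own enol (2-pyranone formation) faster than it O-acylates the moderately nucleophilic phenol, or the aryloxide may be expelled by lactonization or Claisen closure during the base treatment instead of the aldol closure. Fallback, setting out from 8 and returning at 12: the B–C ester would be made by conventional depside coupling with ring B taken from the aromatic pool. Methyl orsellinate 13 would be bis-allylated (allyl bromide, K2CO3, DMF, 60 °C) to methyl 2,4-bis(allyloxy)-6-methylbenzoate F1. Saponification (KOH, DMSO–H2O, 90 °C) would give 2,4-bis(allyloxy)-6-methylbenzoic acid F2. Condensation of that acid with phenol 8 by (CF3CO)2O in toluene at room temperature should give benzyl 4-{[2,4-bis(allyloxy)-6-methylbenzoyl]oxy}-2-(benzyloxy)-6-methylbenzoate F3. Both allyl ethers would then be removed with Pd(PPh3)4 and morpholine in THF, which leaves the benzyl groups in place and gives 12.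

2. Step 8. The persulfate hydroxylation may stop at low conversion or over-oxidize the electron-rich ring, and the triol may be oxidized by air during isolation. Fallback, setting out from 13 and returning at 16: the C5 oxygen would be introduced by halogenation and boron oxidation. Dibenzylation of 13 (BnBr, K2CO3, DMF, 60 °C) would give methyl 2,4-bis(benzyloxy)-6-methylbenzoate F4. Bromination with N-bromosuccinimide in MeCN at 0 °C should go to C5 (para to the 2-benzyloxy group; the site between the two ethers is more crowded) to give methyl 2,4-bis(benzyloxy)-5-bromo-6-methylbenzoate F5. Miyaura borylation (bis(pinacolato)diboron, PdCl2(dppf), KOAc, dioxane, 90 °C) would give methyl 2,4-bis(benzyloxy)-6-methyl-5-(4,4,5,5-tetramethyl-1,3,2-dioxaborolan-2-yl)benzoate F6. Oxidation (H2O2, NaOH, THF, 0 °C) would give methyl 2,4-bis(benzyloxy)-5-hydroxy-6-methylbenzoate F7, and benzylation (BnBr, K2CO3, DMF) would rejoin the route at 16.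

3. Step 2. The acidic β-diketone product may quench unreacted dianion by proton transfer, O-acylation may compete, and the sensitive diketo-dioxinone may decompose on isolation. Fallback, setting out from 1 and returning at 3: the chain would be assembled with a removable ester as activating group. The lithium dienolate of 1 (LiN(SiMe3)2, THF, −78 °C) would be acylated with allyl 3-chloro-3-oxopropanoate (allyl malonyl chloride) to give allyl 4-(2,2-dimethyl-4-oxo-4H-1,3-dioxin-6-yl)-3-oxobutanoate F8. C-Acetylation at the doubly activated methylene (MgCl2, pyridine, AcCl, CH2Cl2, 0 °C) would give allyl 2-acetyl-4-(2,2-dimethyl-4-oxo-4H-1,3-dioxin-6-yl)-3-oxobutanoate F9. Pd(PPh3)4 with morpholine in THF would then remove the allyl group, and the resulting β-keto acid should lose CO2 to give 3.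

**Further compounds**
F1 | step 7 | methyl 2,4-bis(allyloxy)-6-methylbenzoate | COC(=O)c1c(C)cc(OCC=C)cc1OCC=C
F2 | step 7 | 2,4-bis(allyloxy)-6-methylbenzoic acid | Cc1cc(OCC=C)cc(OCC=C)c1C(=O)O
F3 | step 7 | benzyl 4-{[2,4-bis(allyloxy)-6-methylbenzoyl]oxy}-2-(benzyloxy)-6-methylbenzoate | Cc1cc(OCC=C)cc(OCC=C)c1C(=O)Oc1cc(C)c(C(=O)OCc2ccccc2)c(OCc2ccccc2)c1
F4 | step 8 | methyl 2,4-bis(benzyloxy)-6-methylbenzoate | COC(=O)c1c(C)cc(OCc2ccccc2)cc1OCc1ccccc1
F5 | step 8 | methyl 2,4-bis(benzyloxy)-5-bromo-6-methylbenzoate | COC(=O)c1c(C)c(Br)c(OCc2ccccc2)cc1OCc1ccccc1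
F6 | step 8 | methyl 2,4-bis(benzyloxy)-6-methyl-5-(4,4,5,5-tetramethyl-1,3,2-dioxaborolan-2-yl)benzoate | COC(=O)c1c(C)c(B2OC(C)(C)C(C)(C)O2)c(OCc2ccccc2)cc1OCc1ccccc1
F7 | step 8 | methyl 2,4-bis(benzyloxy)-5-hydroxy-6-methylbenzoate | COC(=O)c1c(C)c(O)c(OCc2ccccc2)cc1OCc1ccccc1
F8 | step 2 | allyl 4-(2,2-dimethyl-4-oxo-4H-1,3-dioxin-6-yl)-3-oxobutanoate | C=CCOC(=O)CC(=O)CC1=CC(=O)OC(C)(C)O1
F9 | step 2 | allyl 2-acetyl-4-(2,2-dimethyl-4-oxo-4H-1,3-dioxin-6-yl)-3-oxobutanoate | C=CCOC(=O)C(C(C)=O)C(=O)CC1=CC(=O)OC(C)(C)O1
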